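## Retrosynthetic overview
1. Tatanan B (38) comes from the spirodienone phenol 36 by O‑methylation and vinyl → ethyl hydrogenation.
2. 36 comes from the bis‑phenol allyl carbonate 35 by Pd(0) dearomative allylic alkylation. The C1–C6 bond closes the cyclohexane and creates the spiro centre in one step (last ring), setting C1, C5 and C6.
3. 35 comes from carbinol 30 by C5 deoxygenation and C1 homologation. 30 is the key union of three fragments of about twenty heavy atoms each: lactone 27 plus two molecules of aryl bromide 14 (both C5–aryl bonds).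
4. 27 carries the C2–C4 triad and comes from α‑methylation, face‑selective hydrogenation and Suzuki coupling of enol triflate 23 with boronate 7. Its δ‑lactone (first ring, temporary) is built from (S)‑Roche ester and t‑BuOAc.
5. Arenes: 7 from 1,4‑benzoquinone (Thiele acetoxylation), 14 from hydroquinone (ortho‑lithiation/oxidation).

Convention (assumed): C1–C6 are the cyclohexane atoms in the order of the target SMILES (C1 Et, C2 Me, C3 Ar, C4 Me, C5 Ar, C6 spiro). Et, C2‑Me, C3‑Ar and C5‑Ar lie on one face; C4‑Me and the MeO‑bearing sp2 carbon on C6 lie on the other. Ar = 2,4,5‑trimethoxyphenyl.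

## Route

Step 1
Reactants: 1 1,4-benzoquinone
Product: 2 benzene-1,2,4-triyl triacetate
Conditions: Ac2O, cat. H2SO4, 40–50 °C
Reagents that add atoms: acetic anhydride, CC(=O)OC(C)=O
Why: Thiele–Winterstein acetoxylation: the acid‑activated quinone takes up acetate by 1,4‑addition and the resulting hydroquinone is peracetylated, which installs the third ring oxygen.

Step 2
Reactants: 2 benzene-1,2,4-triyl triacetate
Product: 4 1,2,4-trimethoxybenzene, via benzene-1,2,4-triol 3 (not isolated)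
Conditions: NaOH, Me2SO4, MeOH–H2O, N2, 0 °C → reflux
Reagents that add atoms: dimethyl sulfate, COS(=O)(=O)OC
Why: Saponification frees the air‑sensitive triol, which is O‑methylated at once under nitrogen (Williamson ether synthesis).

Step 3
Reactants: 4 1,2,4-trimethoxybenzene
Product: 5 1-bromo-2,4,5-trimethoxybenzene
Conditions: NBS, MeCN, 0 °C
Reagents that add atoms: N-bromosuccinimide, O=C1CCC(=O)N1Br
Why: Electrophilic aromatic bromination goes to the only unhindered position that is ortho/para to two methoxy groups.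

Step 4
Reactants: 5 1-bromo-2,4,5-trimethoxybenzene
Product: 7 2-(2,4,5-trimethoxyphenyl)-4,4,5,5-tetramethyl-1,3,2-dioxaborolane, via (2,4,5-trimethoxyphenyl)lithium 6 (not isolated)
Conditions: n-BuLi, THF, −78 °C; i-PrOBpin, −78 °C → rt; H2O
Reagents that add atoms: 2-isopropoxy-4,4,5,5-tetramethyl-1,3,2-dioxaborolane, CC(C)OB1OC(C)(C)C(C)(C)O1
Why: Br–Li exchange and borylation give the pinacol boronate, which resists protodeboronation better than the electron‑rich boronic acid.

Step 5
Reactants: 8 hydroquinone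
Product: 9 1,4-dimethoxybenzene
Conditions: MeI, K2CO3, acetone, reflux
Reagents that add atoms: iodomethane, CI
Why: Double Williamson ether synthesis on the phenoxide.

Step 6
Reactants: 9 1,4-dimethoxybenzene
Product: 12 2,5-dimethoxyphenol, via (2,5-dimethoxyphenyl)lithium 10 (not isolated), via dimethyl (2,5-dimethoxyphenyl)boronate 11 (not isolated)
Conditions: n-BuLi, TMEDA, Et2O, 0 °C → rt; B(OMe)3, −78 °C → rt; 30% H2O2, AcOH, 0 °C → rt
Reagents that add atoms: hydrogen peroxide, OO
Why: Directed ortho‑lithiation, borate trapping and oxidative C→O 1,2‑aryl shift replace one ortho C–H by OH.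

Step 7
Reactants: 12 2,5-dimethoxyphenol
Product: 13 tert-butyl(2,5-dimethoxyphenoxy)dimethylsilane
Conditions: TBSCl, imidazole, DMF, rt
Reagents that add atoms: tert-butyldimethylsilyl chloride, CC(C)(C)[Si](C)(C)Cl
Why: Silyl protection of the phenol gives an ether that tolerates organolithiums and acid but is cleaved by fluoride.

Step 8
Reactants: 13 tert-butyl(2,5-dimethoxyphenoxy)dimethylsilane
Product: 14 (4-bromo-2,5-dimethoxyphenoxy)(tert-butyl)dimethylsilane
Conditions: NBS, MeCN, 0 °C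
Reagents that add atoms: N-bromosuccinimide, O=C1CCC(=O)N1Br
Why: Electrophilic aromatic bromination occurs para to the silyloxy group and ortho to OMe, the doubly activated position of a 1,2,4‑trioxygenated arene.

Step 9
Reactants: 15 methyl (2S)-3-hydroxy-2-methylpropanoate
Product: 16 methyl (2S)-3-(tert-butyldimethylsilyloxy)-2-methylpropanoate
Conditions: TBSCl, imidazole, CH2Cl2, rt
Reagents that add atoms: tert-butyldimethylsilyl chloride, CC(C)(C)[Si](C)(C)Cl
Why: Silylation of the primary alcohol leaves untouched the chiral‑pool stereocentre that becomes C2.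

Step 10
Reactants: 16 methyl (2S)-3-(tert-butyldimethylsilyloxy)-2-methylpropanoate; 17 tert-butyl acetate
Product: 19 tert-butyl (4S)-5-(tert-butyldimethylsilyloxy)-4-methyl-3-oxopentanoate, via lithium enolate of tert-butyl acetate 18 (not isolated)
Conditions: LDA (3.3 equiv), 17 (3.3 equiv), THF, −78 °C; 16, −78 → 0 °C; AcOH
Reagents that add atoms: none
Why: Crossed Claisen condensation in which the product rests as its chelated β‑keto ester enolate, so the neighbouring stereocentre is not enolised.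

Step 11
Reactants: 19 tert-butyl (4S)-5-(tert-butyldimethylsilyloxy)-4-methyl-3-oxopentanoate
Product: 22 (5S)-5-methyloxane-2,4-dione, via hydroxy keto ester 20 (not isolated), via acylketene 21 (not isolated)
Conditions: 48% aq HF, MeCN, 0 °C; then PhMe, 110 °C
Reagents that add atoms: none
Why: After desilylation the tert‑butyl β‑keto ester loses t‑BuOH thermally and the δ‑hydroxyl traps the acylketene to close the six‑membered β‑keto lactone under neutral conditions.

Step 12
Reactants: 22 (5S)-5-methyloxane-2,4-dione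
Product: 23 (3S)-3-methyl-6-oxo-3,6-dihydro-2H-pyran-4-yl trifluoromethanesulfonate
Conditions: Tf2O, Et3N, CH2Cl2, −78 °C
Reagents that add atoms: trifluoromethanesulfonic anhydride, O=S(=O)(OS(=O)(=O)C(F)(F)F)C(F)(F)F
Why: O‑sulfonylation of the vinylogous acid at the 4‑oxygen gives the conjugated enol triflate, and deprotonation takes place only between the two carbonyl groups.

Step 13
Reactants: 23 (3S)-3-methyl-6-oxo-3,6-dihydro-2H-pyran-4-yl trifluoromethanesulfonate; 7 2-(2,4,5-trimethoxyphenyl)-4,4,5,5-tetramethyl-1,3,2-dioxaborolane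
Product: 24 (5R)-5-methyl-4-(2,4,5-trimethoxyphenyl)-5,6-dihydro-2H-pyran-2-one
Conditions: Pd(PPh3)4 (5 mol %), CsF, DME, 80 °C
Reagents that add atoms: none
Why: Suzuki–Miyaura coupling of an activated enol triflate under fluoride activation forms the C3–Ar bond without hydrolysing the lactone or deprotonating the γ‑position.

Step 14
Reactants: 24 (5R)-5-methyl-4-(2,4,5-trimethoxyphenyl)-5,6-dihydro-2H-pyran-2-one
Product: 25 (4R,5R)-5-methyl-4-(2,4,5-trimethoxyphenyl)oxan-2-one (4,5-cis)
Conditions: H2 (1 atm), 10% Pd/C, EtOAc, rt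
Reagents that add atoms: none
Why: Heterogeneous syn‑hydrogenation: A(1,2) strain with the twisted aryl group holds the methyl pseudoaxial, so H2 arrives from the opposite face and the aryl group ends cis to the methyl (sets C3).

Step 15
Reactants: 25 (4R,5R)-5-methyl-4-(2,4,5-trimethoxyphenyl)oxan-2-one
Product: 27 (3R,4S,5R)-3,5-dimethyl-4-(2,4,5-trimethoxyphenyl)oxan-2-one (3,4-trans/4,5-cis), via lithium lactone enolate 26 (not isolated)
Conditions: LDA, THF, −78 °C; MeI, −78 → −40 °C
Reagents that add atoms: iodomethane, CI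
Why: Lactone enolate alkylation in which MeI approaches the face opposite to the cis‑disposed aryl and methyl groups, giving the 3,4‑trans product (sets C4).

Step 16
Reactants: 27 (3R,4S,5R)-3,5-dimethyl-4-(2,4,5-trimethoxyphenyl)oxan-2-one; 14 (4-bromo-2,5-dimethoxyphenoxy)(tert-butyl)dimethylsilane (2.6 equiv, two incorporated)
Product: 30 (2R,3S,4R)-1,1-bis[4-(tert-butyldimethylsilyloxy)-2,5-dimethoxyphenyl]-2,4-dimethyl-3-(2,4,5-trimethoxyphenyl)pentane-1,5-diol, via aryllithium 28 (not isolated), via lithium keto alkoxide 29 (not isolated)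
Conditions: 14, n-BuLi, THF, −78 °C; 27, −78 → 0 °C; H2O
Reagents that add atoms: none
Why: Br–Li exchange and double 1,2‑addition of the ortho‑methoxy‑chelated aryllithium to the lactone (ring opening to the ketone, then second addition) join the three fragments, and no stereocentre arises at C5 because the two aryl groups are identical.

Step 17
Reactants: 30 the diaryl carbinol diol
Product: 31 (2R,3R,4R)-5,5-bis[4-(tert-butyldimethylsilyloxy)-2,5-dimethoxyphenyl]-2,4-dimethyl-3-(2,4,5-trimethoxyphenyl)pentan-1-ol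
Conditions: Et3SiH (5 equiv), TFA (5 equiv), CH2Cl2, −40 → 0 °C
Reagents that add atoms: none
Why: Kursanov–Parnes ionic hydrogenation: TFA ionises only the doubly benzylic carbinol, and excess silane delivers hydride faster than C4 loses a proton to a badly strained tetrasubstituted 1,1‑diarylalkene, so C4 is retained.

Step 18
Reactants: 31 the primary alcohol
Product: 32 (2R,3R,4R)-5,5-bis[4-(tert-butyldimethylsilyloxy)-2,5-dimethoxyphenyl]-2,4-dimethyl-3-(2,4,5-trimethoxyphenyl)pentanal
Conditions: Dess–Martin periodinane, CH2Cl2, 0 °C → rt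
Reagents that add atoms: none
Why: Dess–Martin oxidation stops at the aldehyde under near‑neutral conditions, sparing the α‑stereocentre C2, the electron‑rich arenes and the aryl silyl ethers.

Step 19
Reactants: 32 the aldehyde
Product: 34 (4R,5R,6R)-7,7-bis[4-(tert-butyldimethylsilyloxy)-2,5-dimethoxyphenyl]-4,6-dimethyl-5-(2,4,5-trimethoxyphenyl)hept-1-en-3-yl methyl carbonate (C3 epimer mixture), via bromomagnesium allylic alkoxide 33 (not isolated)
Conditions: CH2=CHMgBr, THF, −78 °C; ClCO2Me, −78 °C → rt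
Reagents that add atoms: vinylmagnesium bromide, C=C[Mg]Br; methyl chloroformate, COC(=O)Cl
Why: Grignard 1,2‑addition and in‑flask acylation of the alkoxide give the allylic carbonate, and the carbinol configuration is irrelevant because both epimers later give the same π‑allyl complex.

Step 20
Reactants: 34 the bis-silyl allylic carbonate
Product: 35 (4R,5R,6R)-7,7-bis(4-hydroxy-2,5-dimethoxyphenyl)-4,6-dimethyl-5-(2,4,5-trimethoxyphenyl)hept-1-en-3-yl methyl carbonate (C3 epimer mixture)
Conditions: TBAF, AcOH, THF, 0 °C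
Reagents that add atoms: none
Why: Buffered fluoride desilylation frees both phenols without leaving phenoxide that could attack the carbonate.

Step 21
Reactants: 35 the bis-phenol allylic carbonate
Product: 36 (6S,7R,8R,9S,10R,11R)-7-ethenyl-11-(4-hydroxy-2,5-dimethoxyphenyl)-1,4-dimethoxy-8,10-dimethyl-9-(2,4,5-trimethoxyphenyl)spiro[5.5]undeca-1,4-dien-3-one
Conditions: Pd2(dba)3·CHCl3 (5 mol %), PPh3 (25 mol %), CH2Cl2, rt
Reagents that add atoms: none
Why: Intramolecular Pd‑catalysed dearomative Tsuji–Trost (ipso‑Friedel–Crafts) allylation: both carbonate epimers ionise to one equilibrating π‑allyl complex, the liberated methoxide deprotonates a phenol, and its para carbon attacks the internal allyl terminus through the chair in which C3‑Ar, C4‑Me, the spectator aryl at C5 and the new vinyl at C1 are equatorial and only C2‑Me is axial, which selects one of the two diastereotopic aryl groups (sets C5), fixes C1, and places the MeO‑bearing ortho carbon of the attacking ring equatorial, away from the axial C2 methyl (sets C6).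

Step 22
Reactants: 36 the spirodienone phenol
Product: 37 (6S,7R,8R,9S,10R,11R)-7-ethenyl-1,4-dimethoxy-8,10-dimethyl-9,11-bis(2,4,5-trimethoxyphenyl)spiro[5.5]undeca-1,4-dien-3-one
Conditions: MeI, K2CO3, acetone, rt
Reagents that add atoms: iodomethane, CI
Why: Williamson methylation of the remaining phenol completes the second trimethoxyphenyl group, and the non‑enolisable dienone is inert to carbonate.

Step 23
Reactants: 37 the vinyl spirodienone
Product: 38 tatanan B, (6S,7R,8S,9S,10R,11R)-7-ethyl-1,4-dimethoxy-8,10-dimethyl-9,11-bis(2,4,5-trimethoxyphenyl)spiro[5.5]undeca-1,4-dien-3-one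
Conditions: H2 (1–3 atm), RhCl(PPh3)3 (10 mol %), benzene–EtOH, rt
Reagents that add atoms: none
Why: Wilkinson hydrogenation reduces only the monosubstituted alkene and leaves the trisubstituted methoxy‑bearing dienone C=C bonds and all stereocentres alone (the C8 descriptor changes from R to S only through the CIP ranking).

## Compound list
1 | 1,4-benzoquinone | O=C1C=CC(=O)C=C1 | starting material
2 | benzene-1,2,4-triyl triacetate | CC(=O)Oc1ccc(OC(C)=O)c(OC(C)=O)c1 | intermediate
3 | benzene-1,2,4-triol (not isolated) | Oc1ccc(O)c(O)c1 | intermediate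
4 | 1,2,4-trimethoxybenzene | COc1ccc(OC)c(OC)c1 | intermediate
5 | 1-bromo-2,4,5-trimethoxybenzene | COc1cc(OC)c(OC)cc1Br | intermediate
6 | (2,4,5-trimethoxyphenyl)lithium (not isolated) | [Li]c1cc(OC)c(OC)cc1OC | intermediate
7 | 2-(2,4,5-trimethoxyphenyl)-4,4,5,5-tetramethyl-1,3,2-dioxaborolane | CC1(C)OB(OC1(C)C)c1cc(OC)c(OC)cc1OC | intermediate
8 | hydroquinone | Oc1ccc(O)cc1 | starting material
9 | 1,4-dimethoxybenzene | COc1ccc(OC)cc1 | intermediate
10 | (2,5-dimethoxyphenyl)lithium (not isolated) | [Li]c1cc(OC)ccc1OC | intermediate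
11 | dimethyl (2,5-dimethoxyphenyl)boronate (not isolated) | COB(OC)c1cc(OC)ccc1OC | intermediate
12 | 2,5-dimethoxyphenol | Oc1cc(OC)ccc1OC | intermediate
13 | tert-butyl(2,5-dimethoxyphenoxy)dimethylsilane | CC(C)(C)[Si](C)(C)Oc1cc(OC)ccc1OC | intermediate
14 | (4-bromo-2,5-dimethoxyphenoxy)(tert-butyl)dimethylsilane | CC(C)(C)[Si](C)(C)Oc1cc(OC)c(Br)cc1OC | intermediate
15 | methyl (2S)-3-hydroxy-2-methylpropanoate, (S)-Roche ester | OC[C@H](C)C(=O)OC | starting material
16 | methyl (2S)-3-(tert-butyldimethylsilyloxy)-2-methylpropanoate | CC(C)(C)[Si](C)(C)OC[C@H](C)C(=O)OC | intermediate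
17 | tert-butyl acetate | CC(=O)OC(C)(C)C | starting material
18 | lithium enolate of tert-butyl acetate (not isolated) | C=C(O[Li])OC(C)(C)C | intermediate
19 | tert-butyl (4S)-5-(tert-butyldimethylsilyloxy)-4-methyl-3-oxopentanoate | CC(C)(C)[Si](C)(C)OC[C@H](C)C(=O)CC(=O)OC(C)(C)C | intermediate
20 | tert-butyl (4S)-5-hydroxy-4-methyl-3-oxopentanoate (not isolated) | OC[C@H](C)C(=O)CC(=O)OC(C)(C)C | intermediate
21 | (4S)-5-hydroxy-4-methyl-3-oxopent-1-en-1-one, acylketene (not isolated) | OC[C@H](C)C(=O)C=C=O | intermediate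
22 | (5S)-5-methyloxane-2,4-dione | C1[C@H](C)C(=O)CC(=O)O1 | intermediate
23 | (3S)-3-methyl-6-oxo-3,6-dihydro-2H-pyran-4-yl trifluoromethanesulfonate | C1[C@H](C)C(OS(=O)(=O)C(F)(F)F)=CC(=O)O1 | intermediate
24 | (5R)-5-methyl-4-(2,4,5-trimethoxyphenyl)-5,6-dihydro-2H-pyran-2-one | C1[C@H](C)C(c2cc(OC)c(OC)cc2OC)=CC(=O)O1 | intermediate
25 | (4R,5R)-5-methyl-4-(2,4,5-trimethoxyphenyl)oxan-2-one (4,5-cis) | C1[C@H](C)[C@H](c2cc(OC)c(OC)cc2OC)CC(=O)O1 | intermediate
26 | lithium enolate of lactone 25 (not isolated) | C1[C@H](C)[C@H](c2cc(OC)c(OC)cc2OC)C=C(O[Li])O1 | intermediate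
27 | (3R,4S,5R)-3,5-dimethyl-4-(2,4,5-trimethoxyphenyl)oxan-2-one (3,4-trans/4,5-cis) | C1[C@H](C)[C@H](c2cc(OC)c(OC)cc2OC)[C@@H](C)C(=O)O1 | intermediate
28 | [4-(tert-butyldimethylsilyloxy)-2,5-dimethoxyphenyl]lithium (not isolated) | [Li]c1cc(OC)c(O[Si](C)(C)C(C)(C)C)cc1OC | intermediate
29 | lithium alkoxide of the ring-opened (2R,3S,4R) aryl ketone (not isolated) | [Li]OC[C@H](C)[C@H](c1cc(OC)c(OC)cc1OC)[C@@H](C)C(=O)c1cc(OC)c(O[Si](C)(C)C(C)(C)C)cc1OC | intermediate
30 | (2R,3S,4R)-1,1-bis[4-(tert-butyldimethylsilyloxy)-2,5-dimethoxyphenyl]-2,4-dimethyl-3-(2,4,5-trimethoxyphenyl)pentane-1,5-diol | OC[C@H](C)[C@H](c1cc(OC)c(OC)cc1OC)[C@@H](C)C(O)(c1cc(OC)c(O[Si](C)(C)C(C)(C)C)cc1OC)c1cc(OC)c(O[Si](C)(C)C(C)(C)C)cc1OC | intermediate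
31 | (2R,3R,4R)-5,5-bis[4-(tert-butyldimethylsilyloxy)-2,5-dimethoxyphenyl]-2,4-dimethyl-3-(2,4,5-trimethoxyphenyl)pentan-1-ol | OC[C@H](C)[C@H](c1cc(OC)c(OC)cc1OC)[C@@H](C)C(c1cc(OC)c(O[Si](C)(C)C(C)(C)C)cc1OC)c1cc(OC)c(O[Si](C)(C)C(C)(C)C)cc1OC | intermediate
32 | (2R,3R,4R)-5,5-bis[4-(tert-butyldimethylsilyloxy)-2,5-dimethoxyphenyl]-2,4-dimethyl-3-(2,4,5-trimethoxyphenyl)pentanal | O=C[C@H](C)[C@H](c1cc(OC)c(OC)cc1OC)[C@@H](C)C(c1cc(OC)c(O[Si](C)(C)C(C)(C)C)cc1OC)c1cc(OC)c(O[Si](C)(C)C(C)(C)C)cc1OC | intermediate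
33 | bromomagnesium alkoxide of the vinyl carbinol, C1 epimers (not isolated) | C=CC(O[Mg]Br)[C@H](C)[C@H](c1cc(OC)c(OC)cc1OC)[C@@H](C)C(c1cc(OC)c(O[Si](C)(C)C(C)(C)C)cc1OC)c1cc(OC)c(O[Si](C)(C)C(C)(C)C)cc1OC | intermediate
34 | (4R,5R,6R)-7,7-bis[4-(tert-butyldimethylsilyloxy)-2,5-dimethoxyphenyl]-4,6-dimethyl-5-(2,4,5-trimethoxyphenyl)hept-1-en-3-yl methyl carbonate (C3 epimer mixture) | C=CC(OC(=O)OC)[C@H](C)[C@H](c1cc(OC)c(OC)cc1OC)[C@@H](C)C(c1cc(OC)c(O[Si](C)(C)C(C)(C)C)cc1OC)c1cc(OC)c(O[Si](C)(C)C(C)(C)C)cc1OC | intermediate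
35 | (4R,5R,6R)-7,7-bis(4-hydroxy-2,5-dimethoxyphenyl)-4,6-dimethyl-5-(2,4,5-trimethoxyphenyl)hept-1-en-3-yl methyl carbonate (C3 epimer mixture) | C=CC(OC(=O)OC)[C@H](C)[C@H](c1cc(OC)c(OC)cc1OC)[C@@H](C)C(c1cc(OC)c(O)cc1OC)c1cc(OC)c(O)cc1OC | intermediate
36 | (6S,7R,8R,9S,10R,11R)-7-ethenyl-11-(4-hydroxy-2,5-dimethoxyphenyl)-1,4-dimethoxy-8,10-dimethyl-9-(2,4,5-trimethoxyphenyl)spiro[5.5]undeca-1,4-dien-3-one | C=C[C@@H]1[C@H](C)[C@H](c2cc(OC)c(OC)cc2OC)[C@@H](C)[C@H](c2cc(OC)c(O)cc2OC)[C@]12C=C(OC)C(=O)C=C2OC | intermediate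
37 | (6S,7R,8R,9S,10R,11R)-7-ethenyl-1,4-dimethoxy-8,10-dimethyl-9,11-bis(2,4,5-trimethoxyphenyl)spiro[5.5]undeca-1,4-dien-3-one | C=C[C@@H]1[C@H](C)[C@H](c2cc(OC)c(OC)cc2OC)[C@@H](C)[C@H](c2cc(OC)c(OC)cc2OC)[C@]12C=C(OC)C(=O)C=C2OC | intermediate
38 | tatanan B, (6S,7R,8S,9S,10R,11R)-7-ethyl-1,4-dimethoxy-8,10-dimethyl-9,11-bis(2,4,5-trimethoxyphenyl)spiro[5.5]undeca-1,4-dien-3-one | CC[C@@H]1[C@H](C)[C@H](c2cc(OC)c(OC)cc2OC)[C@@H](C)[C@H](c2cc(OC)c(OC)cc2OC)[C@]12C=C(OC)C(=O)C=C2OC | target

## Step count and risks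
Total step count: 23.
Longest linear sequence: 15 steps (steps 9–23 from 15). The path through steps 1–4 and 13–23 from 1 is equally long. The path from 8 is 12 steps.

**Step 16.** The second aryl addition may stall at the hindered, enolisable ketone. The fallback sets out from lactone 27 and comes back at alcohol 31, so carbinol 30 and step 17 are bypassed.
- One equivalent of aryllithium 28 is added to 27 at −78 °C and quenched cold to give the hydroxy ketone F1.
- TsNHNH2 (MeOH, 60 °C) converts it into the N‑tosylhydrazone F2.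
- A second portion of 28 is quenched with B(Oi‑Pr)3 and hydrolysed to the arylboronic acid F3.
- Heating the hydrazone and the boronic acid with K2CO3 in dioxane at 110 °C (Barluenga–Valdés metal‑free reductive coupling) makes the second C5–aryl bond and the C5–H bond in one operation, without a carbonyl addition or a carbocation, and gives 31.

**Step 17.** A long‑lived C5 cation could lose the C4 proton and epimerise C4, or be captured by the C3 aryl group. The fallback sets out from carbinol 30, comes back at 31, and replaces the cation by an anionic quinone‑methide pathway.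
- TBAF in THF–MeOH in the presence of NaBH4 strips both aryl silyl ethers to give the tetraol F4.
- Its phenoxide expels hydroxide to give the quinone methide (fuchsone) F5.
- 1,6‑Hydride addition traps this at once as the bis‑phenol alcohol F6.
- Exhaustive silylation (TBSCl, imidazole, DMF) gives the tris‑silyl ether F7.
- PPTS in MeOH removes only the primary alkyl silyl ether, because aryl silyl ethers are acid‑stable, and returns 31.

**Step 21.** The risks are the choice between the two aryl groups, the C6 configuration (the C6 epimer belongs to the tatanan C series and would have to be separated), and elimination of the π‑allyl complex to a diene. The fallback sets out from aldehyde 32, comes back at 36, and reverses the polarity of the ring closure.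
- Wittig olefination with Ph3P=CHCH2SiMe3 gives the (Z)‑allylsilane F8.
- K2CO3 in MeOH cleaves only the aryl silyl ethers to give the bis‑phenol allylsilane F9.
- PhI(OAc)2 (1 equiv) in (CF3)2CHOH at −20 °C oxidises one phenol to a phenoxenium ion.
- The allylsilane terminus C1 captures it at the para carbon (oxidative Hosomi–Sakurai‑type dearomatisation) through the same chair, releasing the vinyl group and giving 36.

Further compounds
F1 | step 16 | (2R,3S,4R)-1-[4-(tert-butyldimethylsilyloxy)-2,5-dimethoxyphenyl]-5-hydroxy-2,4-dimethyl-3-(2,4,5-trimethoxyphenyl)pentan-1-one | OC[C@H](C)[C@H](c1cc(OC)c(OC)cc1OC)[C@@H](C)C(=O)c1cc(OC)c(O[Si](C)(C)C(C)(C)C)cc1OC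
F2 | step 16 | N-tosylhydrazone of F1 (C2–C4 as in 27) | OC[C@H](C)[C@H](c1cc(OC)c(OC)cc1OC)[C@@H](C)C(=NNS(=O)(=O)c1ccc(C)cc1)c1cc(OC)c(O[Si](C)(C)C(C)(C)C)cc1OC
F3 | step 16 | [4-(tert-butyldimethylsilyloxy)-2,5-dimethoxyphenyl]boronic acid | OB(O)c1cc(OC)c(O[Si](C)(C)C(C)(C)C)cc1OC
F4 | step 17 | (2R,3S,4R)-1,1-bis(4-hydroxy-2,5-dimethoxyphenyl)-2,4-dimethyl-3-(2,4,5-trimethoxyphenyl)pentane-1,5-diol | OC[C@H](C)[C@H](c1cc(OC)c(OC)cc1OC)[C@@H](C)C(O)(c1cc(OC)c(O)cc1OC)c1cc(OC)c(O)cc1OC
F5 | step 17 | quinone methide (fuchsone) formed from F4 by loss of water, C2–C4 as in 30 | OC[C@H](C)[C@H](c1cc(OC)c(OC)cc1OC)[C@@H](C)C(c1cc(OC)c(O)cc1OC)=C1C=C(OC)C(=O)C=C1OC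
F6 | step 17 | (2R,3R,4R)-5,5-bis(4-hydroxy-2,5-dimethoxyphenyl)-2,4-dimethyl-3-(2,4,5-trimethoxyphenyl)pentan-1-ol | OC[C@H](C)[C@H](c1cc(OC)c(OC)cc1OC)[C@@H](C)C(c1cc(OC)c(O)cc1OC)c1cc(OC)c(O)cc1OC
F7 | step 17 | tris(tert-butyldimethylsilyl) ether of F6 | CC(C)(C)[Si](C)(C)OC[C@H](C)[C@H](c1cc(OC)c(OC)cc1OC)[C@@H](C)C(c1cc(OC)c(O[Si](C)(C)C(C)(C)C)cc1OC)c1cc(OC)c(O[Si](C)(C)C(C)(C)C)cc1OC
F8 | step 21 | (Z)-allylsilane from 32, bis(aryl silyl ether), C2–C4 as in 32 | C[Si](C)(C)C/C=C\[C@H](C)[C@H](c1cc(OC)c(OC)cc1OC)[C@@H](C)C(c1cc(OC)c(O[Si](C)(C)C(C)(C)C)cc1OC)c1cc(OC)c(O[Si](C)(C)C(C)(C)C)cc1OC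
F9 | step 21 | (Z)-allylsilane bis-phenol, C2–C4 as in 32 | C[Si](C)(C)C/C=C\[C@H](C)[C@H](c1cc(OC)c(OC)cc1OC)[C@@H](C)C(c1cc(OC)c(O)cc1OC)c1cc(OC)c(O)cc1OC
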